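The numbering follows the nonadec-18-ene chain, and the oxolane ring consists of O, C6, C7, C8 and C9. The route rests on cutting C10–C11. The threo O–C9/O–C10 pair, where ring carbon C9 meets acyloxy carbon C10, is read as an opened terminal oxirane. The precursor is acyclic: a (9R)-C9–C10 oxirane carrying C7–OTBS and a C6 chloride. Its trans-lithiated CH2 terminus captures non-8-enylboronic ester, and a strain-releasing 1,2-metallate shift makes C10–C11 with inversion and frees O9. Alkaline peroxide in the same flask converts C10–B into C10–OH. O9 then displaces the C6 chloride and closes the oxolane. One operation delivers the bond, C10, C6, the ring and the only free hydroxyl.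

Key step: step 7

Assumption: the sense of induction in steps 1, 2 and 5 follows the accepted models for these catalysts and reagents. Should one run the other way, its commercially available enantiomer is used.

Step 1
Reactants: 1 heptanal
Product: 2 (2R)-2-chloroheptanal
Conditions: (5R)-5-benzyl-2,2,3-trimethylimidazolidin-4-one·CF3CO2H (5 mol %), 2,3,4,5,6,6-hexachlorocyclohexa-2,4-dien-1-one, acetone, −30 °C; pentane extraction, used at once
Reagents that add atoms: 2,3,4,5,6,6-hexachlorocyclohexa-2,4-dien-1-one, O=C1C(Cl)=C(Cl)C(Cl)=C(Cl)C1(Cl)Cl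
Why: Organocatalytic enamine α-chlorination: the benzyl group of the (5R)-imidazolidinone shields one face of the E-enamine of 1, so the electrophilic chlorine of the quinoid donor should arrive from the open face and set the R chloride centre (the later C6).

Step 2
Reactants: 2 (2R)-2-chloroheptanal; 3 (−)-B-allyldiisopinocampheylborane
Product: 5 (4S,5R)-5-chlorodec-1-en-4-ol, via borinate ester 4 (not isolated)
Conditions: 3 (1 M in pentane), Et2O, −100 → −78 °C; then pH 7 phosphate buffer, MeOH, 30% H2O2, 0 °C → rt
Reagents that add atoms: (−)-B-allyldiisopinocampheylborane 3, C=CCB([C@@H]1C[C@@H]2C[C@H]([C@H]1C)C2(C)C)[C@@H]1C[C@@H]2C[C@H]([C@H]1C)C2(C)C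
Why: Brown allylboration through a closed chair transition state: the (+)-α-pinene-derived reagent should add allyl to the aldehyde face that gives 7S, which is also the 1,2-anti (Cornforth) preference of an α-chloroaldehyde, so reagent and substrate control are matched and the buffered oxidative work-up spares the base-sensitive chlorohydrin.

Step 3
Reactants: 5 (4S,5R)-5-chlorodec-1-en-4-ol
Product: 6 tert-butyl{[(4S,5R)-5-chlorodec-1-en-4-yl]oxy}dimethylsilane
Conditions: t-BuMe2SiOSO2CF3, 2,6-lutidine, CH2Cl2, −78 → 0 °C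
Reagents that add atoms: tert-butyldimethylsilyl trifluoromethanesulfonate, CC(C)(C)[Si](C)(C)OS(=O)(=O)C(F)(F)F
Why: Silyl ether formation with a silyl triflate and a hindered pyridine base protects O7 without generating the alkoxide that would close onto the C6 chloride.

Step 4
Reactants: 6 tert-butyl{[(4S,5R)-5-chlorodec-1-en-4-yl]oxy}dimethylsilane
Product: 7 2-[(2S,3R)-2-(tert-butyldimethylsilyloxy)-3-chlorooctyl]oxirane (both C9 epimers)
Conditions: mCPBA, CH2Cl2, 0 °C → rt
Reagents that add atoms: 3-chloroperoxybenzoic acid, O=C(OO)c1cccc(Cl)c1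
Why: Prilezhaev epoxidation of the only alkene present (the C18–C19 alkene of the target is not yet in the molecule) should give the terminal oxirane as both C9 epimers because the remote centres exert little control.

Step 5
Reactants: 7 2-[(2S,3R)-2-(tert-butyldimethylsilyloxy)-3-chlorooctyl]oxirane (both C9 epimers)
Product: 8 (2R)-2-[(2S,3R)-2-(tert-butyldimethylsilyloxy)-3-chlorooctyl]oxirane
Conditions: (R,R)-N,N'-bis(3,5-di-tert-butylsalicylidene)-1,2-cyclohexanediaminocobalt acetate (1 mol %), H2O (0.55 equiv), THF, 0 °C → rt; chromatography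
Reagents that add atoms: none
Why: Hydrolytic kinetic resolution: the (R,R)-cobalt salen acetate should hydrolyse the (9S)-oxirane selectively at C10 and leave the (9R)-epimer 8, which sets C9 under catalyst control and is separated from the polar diol by chromatography.

Step 6
Reactants: 9 9-bromonon-1-ene
Product: 11 4,4,5,5-tetramethyl-2-(non-8-en-1-yl)-1,3,2-dioxaborolane, via Grignard reagent 10 (not isolated)
Conditions: Mg, THF, rt → 40 °C; then 2-isopropoxy-4,4,5,5-tetramethyl-1,3,2-dioxaborolane, −78 °C → rt; 1 M HCl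
Reagents that add atoms: 2-isopropoxy-4,4,5,5-tetramethyl-1,3,2-dioxaborolane, CC(C)OB1OC(C)(C)C(C)(C)O1; magnesium, [Mg] (in 10 only)
Why: Grignard formation followed by substitution at boron of the isopropoxyboronate (borylation of an organomagnesium reagent) gives the primary alkylboronic ester while the remote alkene is untouched.

Step 7
Reactants: 8 (2R)-2-[(2S,3R)-2-(tert-butyldimethylsilyloxy)-3-chlorooctyl]oxirane; 11 4,4,5,5-tetramethyl-2-(non-8-en-1-yl)-1,3,2-dioxaborolane
Product: 16 (1R)-1-[(2R,4S,5S)-4-(tert-butyldimethylsilyloxy)-5-pentyloxolan-2-yl]dec-9-en-1-ol, via oxiranyllithium 12 (not isolated), via lithium boronate complex 13 (not isolated), via silyloxy boronic ester 14 (not isolated), via chlorodiol 15 (not isolated)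
Conditions: lithium 2,2,6,6-tetramethylpiperidide (LiTMP) added dropwise to 8 + 11, THF, −30 °C; Me3SiOSO2CF3, −78 °C → rt; 2 M NaOH, 30% H2O2, 0 °C → rt; then 50 °C
Reagents that add atoms: hydrogen peroxide, OO (oxygen on C10); trimethylsilyl trifluoromethanesulfonate, C[Si](C)(C)OS(=O)(=O)C(F)(F)F (silyl group of 14 only); lithium 2,2,6,6-tetramethylpiperidide, [Li]N1C(C)(C)CCCC1(C)C (lithium of 12 and 13 only)
Why: Lithium 2,2,6,6-tetramethylpiperidide removes the most accessible acidic proton of 8, the C10 oxirane hydrogen trans to the C8 chain, and the configurationally stable oxiranyllithium 12 is captured in situ, with retention, by boronic ester 11 to give boronate complex 13. In 13 the non-8-enyl group migrates from boron to C10 antiperiplanar to the breaking C10–O bond, a 1,2-metallate rearrangement driven by release of the oxirane strain and by silylation of the departing oxygen, which forms C10–C11 with inversion at C10 and leaves the oxygen on C9; the closest known reaction type is the homologation of boronic esters with lithiated terminal epoxides to syn-1,2-diols, a relative of the Matteson homologation. The silyl trap (14) blocks boron–oxygen syn elimination of the β-oxidoboronate, and alkaline peroxide then oxidises C10–B with retention and strips the labile trimethylsilyl ether to give 15. On warming, the C9 alkoxide displaces the C6 chloride in a 5-exo-tet Williamson closure of the oxolane ring (O, C6, C7, C8, C9) with inversion at C6. C10 (R) is thus controlled solely by the C9 centre of the oxirane through the sequence trans-lithiation, retention, inversion, retention, which translates into the threo C9/C10 pair, and C6 (S) by the chloride centre of step 1, which translates into the C6/C7-cis and C6/C9-trans ring pattern. The step needs oxirane deprotonation rather than loss of HCl from C6 (secured by the bulk of the amide, the low temperature and the in situ trap), five- rather than six-membered closure (O9 against O10, secured by ring-size kinetics) and no oxirane formation from O7 (secured by the silyl ether), and premature closure at the boronate stage would converge on the same product 16.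

Step 8
Reactants: 16 (1R)-1-[(2R,4S,5S)-4-(tert-butyldimethylsilyloxy)-5-pentyloxolan-2-yl]dec-9-en-1-ol; 17 dodecanoyl chloride
Product: 18 (1R)-1-[(2R,4S,5S)-4-(tert-butyldimethylsilyloxy)-5-pentyloxolan-2-yl]dec-9-en-1-yl dodecanoate
Conditions: 17, pyridine, 4-(dimethylamino)pyridine (cat.), CH2Cl2, 0 °C → rt
Reagents that add atoms: dodecanoyl chloride 17, CCCCCCCCCCCC(=O)Cl
Why: DMAP-catalysed acylation (nucleophilic catalysis) meets a single free hydroxyl, the C10–OH unmasked from boron, since O7 is silylated and O9 is the ring oxygen.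

Step 9
Reactants: 18 (1R)-1-[(2R,4S,5S)-4-(tert-butyldimethylsilyloxy)-5-pentyloxolan-2-yl]dec-9-en-1-yl dodecanoate
Product: 19 (1R)-1-[(2R,4S,5S)-4-hydroxy-5-pentyloxolan-2-yl]dec-9-en-1-yl dodecanoate (target)
Conditions: HF·pyridine, THF, 0 °C → rt
Reagents that add atoms: none
Why: Fluoride-driven desilylation under the mildly acidic conditions of HF·pyridine removes the silyl ether from O7 without ester cleavage, acyl migration or change at any stereocentre.

Compound list
1 | heptanal | CCCCCCC=O | starting material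
2 | (2R)-2-chloroheptanal | CCCCC[C@@H](Cl)C=O | intermediate
3 | (−)-B-allyldiisopinocampheylborane (from (+)-α-pinene) | C=CCB([C@@H]1C[C@@H]2C[C@H]([C@H]1C)C2(C)C)[C@@H]1C[C@@H]2C[C@H]([C@H]1C)C2(C)C | starting material
4 | (4S,5R)-5-chlorodec-1-en-4-yl diisopinocampheylborinate | C=CC[C@H](OB([C@@H]1C[C@@H]2C[C@H]([C@H]1C)C2(C)C)[C@@H]1C[C@@H]2C[C@H]([C@H]1C)C2(C)C)[C@H](Cl)CCCCC | intermediate
5 | (4S,5R)-5-chlorodec-1-en-4-ol (anti chlorohydrin) | C=CC[C@H](O)[C@H](Cl)CCCCC | intermediate
6 | tert-butyl{[(4S,5R)-5-chlorodec-1-en-4-yl]oxy}dimethylsilane | C=CC[C@H](O[Si](C)(C)C(C)(C)C)[C@H](Cl)CCCCC | intermediate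
7 | 2-[(2S,3R)-2-(tert-butyldimethylsilyloxy)-3-chlorooctyl]oxirane, both epimers at the oxirane carbon C9 | C1OC1C[C@H](O[Si](C)(C)C(C)(C)C)[C@H](Cl)CCCCC | intermediate
8 | (2R)-2-[(2S,3R)-2-(tert-butyldimethylsilyloxy)-3-chlorooctyl]oxirane | C1O[C@@H]1C[C@H](O[Si](C)(C)C(C)(C)C)[C@H](Cl)CCCCC | intermediate
9 | 9-bromonon-1-ene | C=CCCCCCCCBr | starting material
10 | non-8-en-1-ylmagnesium bromide | C=CCCCCCCC[Mg]Br | intermediate
11 | 4,4,5,5-tetramethyl-2-(non-8-en-1-yl)-1,3,2-dioxaborolane | C=CCCCCCCCB1OC(C)(C)C(C)(C)O1 | intermediate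
12 | oxiranyllithium of 8, lithium on C10 trans to the C8 chain | [Li][C@H]1O[C@@H]1C[C@H](O[Si](C)(C)C(C)(C)C)[C@H](Cl)CCCCC | intermediate
13 | lithium boronate complex, boron on C10 trans to the C8 chain and bearing pinacolate and non-8-enyl | [Li+].C=CCCCCCCC[B-]1(OC(C)(C)C(C)(C)O1)[C@H]2O[C@@H]2C[C@H](O[Si](C)(C)C(C)(C)C)[C@H](Cl)CCCCC | intermediate
14 | (6R,7S,9R,10R)-7-(tert-butyldimethylsilyloxy)-6-chloro-9-(trimethylsilyloxy)nonadec-18-en-10-ylboronic acid pinacol ester | C=CCCCCCCC[C@@H](B1OC(C)(C)C(C)(C)O1)[C@H](O[Si](C)(C)C)C[C@H](O[Si](C)(C)C(C)(C)C)[C@H](Cl)CCCCC | intermediate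
15 | (6R,7S,9R,10R)-7-(tert-butyldimethylsilyloxy)-6-chlorononadec-18-ene-9,10-diol | C=CCCCCCCC[C@@H](O)[C@H](O)C[C@H](O[Si](C)(C)C(C)(C)C)[C@H](Cl)CCCCC | intermediate
16 | (1R)-1-[(2R,4S,5S)-4-(tert-butyldimethylsilyloxy)-5-pentyloxolan-2-yl]dec-9-en-1-ol | C=CCCCCCCC[C@@H](O)[C@H]1C[C@H](O[Si](C)(C)C(C)(C)C)[C@H](CCCCC)O1 | intermediate
17 | dodecanoyl chloride (lauroyl chloride) | CCCCCCCCCCCC(=O)Cl | starting material
18 | (1R)-1-[(2R,4S,5S)-4-(tert-butyldimethylsilyloxy)-5-pentyloxolan-2-yl]dec-9-en-1-yl dodecanoate | C=CCCCCCCC[C@@H](OC(=O)CCCCCCCCCCC)[C@H]1C[C@H](O[Si](C)(C)C(C)(C)C)[C@H](CCCCC)O1 | intermediate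
19 | (1R)-1-[(2R,4S,5S)-4-hydroxy-5-pentyloxolan-2-yl]dec-9-en-1-yl dodecanoate | C=CCCCCCCC[C@@H](OC(=O)CCCCCCCCCCC)[C@H]1C[C@H](O)[C@H](CCCCC)O1 | target

Total step count: 9. Longest linear sequence: 8 (steps 1–5 and 7–9). Step 6 is the side branch.

Steps most likely to fail

**Step 7.** Four processes may go wrong:
- carbenoid decay of the oxiranyllithium before it is captured
- base-induced loss of HCl at C6
- boron–oxygen elimination after the shift
- a sluggish ring closure, or silyl migration from O7 to O9 in the alkaline stage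

The fallback sets out from 8 and comes back at 16. It reverses the order of ring closure and C10–C11 formation. Oxirane 8 is hydrolysed at C10 with water and the (S,S) enantiomer of the cobalt salen acetate, for which 8 is the fast-reacting isomer, to give (2R,4S,5R)-4-(tert-butyldimethylsilyloxy)-5-chlorodecane-1,2-diol F1. AgOSO2CF3 and Ag2O in THF close the ring through O9 (5-exo-tet, inversion at C6) to [(2R,4S,5S)-4-(tert-butyldimethylsilyloxy)-5-pentyloxolan-2-yl]methanol F2. Dess–Martin oxidation gives (2R,4S,5S)-4-(tert-butyldimethylsilyloxy)-5-pentyloxolane-2-carbaldehyde F3. Chelation-controlled addition of Grignard reagent 10 (MgBr2·OEt2, CH2Cl2/Et2O, −78 °C) then forms C10–C11 and should give the threo alcohol 16.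

**Step 5.** The hydrolysis may be slow or poorly discriminating because the bulky β-silyloxy chain sits next to the oxirane. This comes on top of the inherent loss of the unwanted epimer.

The fallback sets out from 5 and comes back at 8. It sets C9 by substrate control instead of resolution. Alcohol 5 is converted with Boc2O and 4-(dimethylamino)pyridine into tert-butyl (4S,5R)-5-chlorodec-1-en-4-yl carbonate F4. IBr in toluene at −80 °C triggers iodocarbonate cyclisation to the cis-4,6-disubstituted (1,3-syn) carbonate (4S,6R)-4-[(1R)-1-chlorohexyl]-6-(iodomethyl)-1,3-dioxan-2-one F5. Brief treatment with K2CO3 in MeOH at 0 °C gives (2S,3R)-3-chloro-1-[(2R)-oxiran-2-yl]octan-2-ol F6. Silylation as in step 3 then gives 8.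

**Step 2.** The labile α-chloroaldehyde may epimerise before or during the addition. Facial selectivity may erode, and the product may be hard to separate from the terpene alcohol.

The fallback sets out from 2 and comes back at 6. It replaces the reagent-controlled allylboration with a substrate-controlled aldol. The lithium enolate of ethyl acetate (LiN(i-Pr)2, THF, −78 °C) adds to 2 with the 1,2-anti (Cornforth) preference to give ethyl (3S,4R)-4-chloro-3-hydroxynonanoate F7. Silylation as in step 3 gives ethyl (3S,4R)-3-(tert-butyldimethylsilyloxy)-4-chlorononanoate F8. Reduction with i-Bu2AlH in CH2Cl2 at −78 °C stops at (3S,4R)-3-(tert-butyldimethylsilyloxy)-4-chlorononanal F9. Wittig methylenation (Ph3P=CH2, THF, −78 → 0 °C) then gives 6.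

Further compounds
F1 | step 7 | (2R,4S,5R)-4-(tert-butyldimethylsilyloxy)-5-chlorodecane-1,2-diol | OC[C@H](O)C[C@H](O[Si](C)(C)C(C)(C)C)[C@H](Cl)CCCCC
F2 | step 7 | [(2R,4S,5S)-4-(tert-butyldimethylsilyloxy)-5-pentyloxolan-2-yl]methanol | OC[C@H]1C[C@H](O[Si](C)(C)C(C)(C)C)[C@H](CCCCC)O1
F3 | step 7 | (2R,4S,5S)-4-(tert-butyldimethylsilyloxy)-5-pentyloxolane-2-carbaldehyde | O=C[C@H]1C[C@H](O[Si](C)(C)C(C)(C)C)[C@H](CCCCC)O1
F4 | step 5 | tert-butyl (4S,5R)-5-chlorodec-1-en-4-yl carbonate | C=CC[C@H](OC(=O)OC(C)(C)C)[C@H](Cl)CCCCC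
F5 | step 5 | (4S,6R)-4-[(1R)-1-chlorohexyl]-6-(iodomethyl)-1,3-dioxan-2-one | IC[C@H]1C[C@@H]([C@H](Cl)CCCCC)OC(=O)O1
F6 | step 5 | (2S,3R)-3-chloro-1-[(2R)-oxiran-2-yl]octan-2-ol | C1O[C@@H]1C[C@H](O)[C@H](Cl)CCCCC
F7 | step 2 | ethyl (3S,4R)-4-chloro-3-hydroxynonanoate | CCOC(=O)C[C@H](O)[C@H](Cl)CCCCC
F8 | step 2 | ethyl (3S,4R)-3-(tert-butyldimethylsilyloxy)-4-chlorononanoate | CCOC(=O)C[C@H](O[Si](C)(C)C(C)(C)C)[C@H](Cl)CCCCC
F9 | step 2 | (3S,4R)-3-(tert-butyldimethylsilyloxy)-4-chlorononanal | O=CC[C@H](O[Si](C)(C)C(C)(C)C)[C@H](Cl)CCCCC
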